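**Retrosynthetic overview**

Numbering (germacrane): ring C1–C10 with C1=C10; C14 is the CO2Me carbon on C10, C15 the CH2OH carbon on C4; lactone O on C6; C7 carries C11(=C13)–C12; isobutyrate on C8.
Enabling feature: C6 and C10 lie 1,5 across the ten-membered ring, C6 is γ to C12, and C7–C11 and C8–O are cis. A temporary C6–C10 bond therefore folds C6–C7–C8–C9–C10 into the cyclopentane of a cis-fused 8,12-lactone (commercial lactone diol 1) and C10, C1–C5, C6 into a fused seven-membered ring.
Key disconnection: the O–C6 bond, made together with C6–C10 scission. A C10 alkoxy radical (from a ring-fusion hydroperoxide) fragments to the ten-membered C10 ketone and a C6 radical, which the C12 carboxylate captures through copper; the lactone moves from O8 to C6.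
Before the key step: C4–C5 by organocatalytic Michael addition of hex-5-enal to the exocyclic enone from 1 (sets C4), C10=C1 by ring-closing metathesis, peroxide by cobalt-catalysed silylperoxidation. After it: C8 acylation, C10 enol triflate and methoxycarbonylation (C14), α-methylenation (C13), desilylation.
Ring order: cyclopentane with 8,12-lactone (bought) → seven-membered ring (step 7) → ten-membered ring together with the 6,12-lactone (step 9).

Key step: step 9

Remark: the dextrorotatory lactone diol 1 (antipode of the common prostaglandin building block) is assumed to be purchasable as a single enantiomer; it supplies C5–C12 with the C7 and C8 configurations of the target.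

**Route**

Step 1
Reactants: 1 lactone diol
Product: 2 primary tosylate (C5–OTs)
Conditions: TsCl (1.05 equiv), pyridine, CH2Cl2, −10 °C
Reagents that add atoms: p-toluenesulfonyl chloride, Cc1ccc(cc1)S(Cl)(=O)=O
Why: Chemoselective sulfonylation of the less hindered primary alcohol beside the secondary one; no stereocentre is touched.

Step 2
Reactants: 2 primary tosylate
Product: 4 exocyclic enone (C6=C5H2, C10=O), via keto tosylate 3 (not isolated)
Conditions: Dess–Martin periodinane, CH2Cl2, 0 → 20 °C; then Et3N, 0 °C; solution used at once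
Reagents that add atoms: none
Why: Dess–Martin oxidation gives a β-tosyloxy ketone that undergoes E1cB elimination to the α-methylene ketone; the configurations lost at C6 and C10 are not needed, and the enone is kept cold and used directly to avoid dimerisation or drift of the double bond into the ring.

Step 3
Reactants: 4 exocyclic enone; 5 hex-5-enal
Product: 6 keto aldehyde (4S)
Conditions: (R)-2-[diphenyl(trimethylsilyloxy)methyl]pyrrolidine (20 mol%), ethyl 3,4-dihydroxybenzoate (20 mol%), CH2Cl2, 0 °C
Reagents that add atoms: none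
Why: Enamine-catalysed Michael addition of an aldehyde to an enone: the diphenyl(silyloxy)methyl group of the (R)-catalyst blocks one face of the E-enamine of 5, so the methylene terminus of 4 is attacked from the open face and C4 is set S, while C6 protonates to the more stable trans ketone and is erased in step 9 in any case.

Step 4
Reactants: 6 keto aldehyde
Product: 7 keto alcohol (C15–OH)
Conditions: NaBH4 (0.4 equiv), EtOH/CH2Cl2, −78 °C
Reagents that add atoms: none
Why: Chemoselective borohydride reduction of an aldehyde beside a ketone at low temperature; it also removes the epimerisable α-position at C4.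

Step 5
Reactants: 7 keto alcohol
Product: 8 silyl ether ketone (C15–OTBDPS)
Conditions: TBDPSCl, imidazole, CH2Cl2, 20 °C
Reagents that add atoms: tert-butyl(chloro)diphenylsilane, CC(C)(C)[Si](Cl)(c1ccccc1)c1ccccc1
Why: Silylation of the primary alcohol (which also drains any lactol form); the ether should survive all later base, radical and palladium steps and blocks C15–O from competing with the carboxylate in step 9.

Step 6
Reactants: 8 silyl ether ketone
Product: 9 diene (C10=CH2 and terminal C1 alkene)
Conditions: Ph3PCH3Br, KOtBu, THF, 0 °C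
Reagents that add atoms: methyltriphenylphosphonium bromide, C[P+](c1ccccc1)(c1ccccc1)c1ccccc1.[Br-]
Why: Wittig methylenation of the cyclopentanone; the non-stabilised ylide is not expected to attack the lactone, and epimerisation at C6 would be without consequence.

Step 7
Reactants: 9 diene
Product: 10 tricyclic alkene (C10=C1 in the new seven-membered ring)
Conditions: second-generation Grubbs catalyst (5 mol%), CH2Cl2 (5 mM), 40 °C
Reagents that add atoms: none
Why: Ring-closing metathesis of a 1,1-disubstituted with a monosubstituted alkene to a trisubstituted cycloheptene, driven by loss of ethylene.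

Step 8
Reactants: 10 tricyclic alkene
Product: 11 triethylsilyl peroxide at C10
Conditions: Co(acac)2 (10 mol%), O2 (1 atm), Et3SiH, ClCH2CH2Cl, 20 °C
Reagents that add atoms: dioxygen, O=O; triethylsilane, CC[SiH](CC)CC
Why: Mukaiyama–Isayama silylperoxidation: hydrogen atom transfer from a cobalt hydride to C1 gives the tertiary C10 radical, which is trapped by O2 and silylated (Markovnikov); the new C10 centre is destroyed in step 9, so its configuration is irrelevant.

Step 9
Reactants: 11 triethylsilyl peroxide
Product: 13 ten-membered keto lactone (C10 ketone, trans 6,12-lactone, free C8–OH), via hydroperoxy acid 12 (not isolated)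
Conditions: LiOH·H2O, THF/H2O, 0 °C; AcOH to pH 6; then Cu(OAc)2·H2O (1.5 equiv), FeSO4·7H2O (1.2 equiv), MeOH/H2O, 0 → 20 °C
Reagents that add atoms: lithium hydroxide monohydrate, [Li+].[OH-].O (its oxygen ends in the carboxyl group that closes the lactone)
Why: Proposed new method: hydroxide cleaves the silyl peroxide and the 8,12-lactone, divalent iron reduces the O–O bond to the C10 alkoxy radical, β-scission of the C6–C10 ring-fusion bond (the only scission that gives a secondary radical) opens the bicyclo[5.3.0]decane to the ten-membered C10 ketone, and the C6 radical is taken up by divalent copper carrying the C12 carboxylate and collapses to the lactone, copper and iron returning to their starting oxidation states. Closest known reaction types: the iron/copper-mediated fragmentation of tertiary and α-alkoxy hydroperoxides, the oxidative β-fragmentation of ring-fusion carbinols to ten-membered ketones, and the copper-mediated conversion of γ-carboxyalkyl radicals into γ-lactones in alkene carbolactonisations. The ten-membered ring is not closed but set free by ring expansion (5 + 7 → 10), and the lactone closes in the 5-exo mode at C6 by C–O reductive elimination from a six-membered trivalent-copper carboxylate. C6 is the only new stereocentre: the planar radical is approached by the carboxylate held on C7 through the rotamer that keeps C5 anti to C8 (C5 beside the small H7), which should give the trans-fused lactone (6R), and the configuration that C6 had in 11 plays no role. The step needs regioselective scission (secondary against primary radical plus loss of the ring fusion), C–O bond formation rather than β-hydride loss at copper (intramolecular carboxylate ligand, supplied as the free carboxylate) and no return to the 8,12-lactone (pH 6, 0 °C, immediate use of 13).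

Step 10
Reactants: 13 ten-membered keto lactone
Product: 14 C8 isobutyrate
Conditions: (iPrCO)2O, DMAP (cat.), pyridine, CH2Cl2, 0 °C
Reagents that add atoms: isobutyric anhydride, CC(C)C(=O)OC(=O)C(C)C
Why: DMAP-catalysed acylation of the secondary alcohol, done at once so that the free C8 hydroxyl cannot draw the lactone back to the 8,12-position.

Step 11
Reactants: 14 C8 isobutyrate
Product: 15 enol triflate (C10(OTf)=C1, E, ring-cis)
Conditions: KN(SiMe3)2 (1.05 equiv), THF, −78 °C; then PhNTf2, −78 → −40 °C
Reagents that add atoms: N-phenylbis(trifluoromethanesulfonimide), O=S(=O)(N(c1ccccc1)S(=O)(=O)C(F)(F)F)C(F)(F)F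
Why: Kinetic deprotonation of the ketone and O-triflation: the bulky amide should take a proton from the unhindered C1 and not from C9, which is shielded by the branched, acyloxy-bearing C8, and the ten-membered ring favours the cis ring enolate, hence the (E)-enol triflate.

Step 12
Reactants: 15 enol triflate
Product: 16 methyl enoate (C14 installed, C1=C10 E)
Conditions: Pd(OAc)2 (5 mol%), Ph2P(CH2)3PPh2, CO (1 atm), MeOH, Et3N, DMF, 50 °C
Reagents that add atoms: carbon monoxide, [C-]#[O+]; methanol, CO
Why: Palladium-catalysed methoxycarbonylation of an enol triflate (oxidative addition, CO insertion, methanolysis) with retention of the double-bond geometry; the homoallylic isobutyrate cannot ionise.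

Step 13
Reactants: 16 methyl enoate
Product: 19 α-methylene lactone silyl ether, via Mannich base 17 (not isolated), via ammonium iodide 18 (not isolated)
Conditions: LiN(SiMe3)2, THF, −78 °C; CH2=NMe2+ I−; then MeI, MeOH; then aq. NaHCO3, 20 °C
Reagents that add atoms: dimethyl(methylidene)ammonium iodide, C=[N+](C)C.[I-]
Why: α-Methylenation of a lactone by Mannich reaction of its lithium enolate with Eschenmoser's salt, quaternisation and E1cB elimination; the γ-lactone is several pKa units more acidic than the open-chain esters, which should make the enolisation selective.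

Step 14
Reactants: 19 α-methylene lactone silyl ether
Product: 20 target
Conditions: HF·pyridine, pyridine/THF, 0 → 20 °C
Reagents that add atoms: none
Why: Fluoride cleavage of the silyl ether under buffered, non-basic conditions that should leave the α-methylene lactone, the enoate and the isobutyrate untouched.

**Compound list**

1 | (3aS,4R,5S,6aR)-5-hydroxy-4-(hydroxymethyl)hexahydro-2H-cyclopenta[b]furan-2-one (commercial dextrorotatory lactone diol; C5–C12) | O=C1C[C@H]2[C@H](CO)[C@@H](O)C[C@H]2O1 | starting material
2 | primary p-toluenesulfonate of 1 (C5–OTs, C10–OH free) | O=C1C[C@H]2[C@H](COS(=O)(=O)c3ccc(C)cc3)[C@@H](O)C[C@H]2O1 | intermediate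
3 | keto tosylate (C10 ketone, C5–OTs) | O=C1C[C@H]2[C@H](COS(=O)(=O)c3ccc(C)cc3)C(=O)C[C@H]2O1 | intermediate (not isolated)
4 | exocyclic enone on the cis-fused 8,12-lactone (C6=C5H2, C10=O; C7, C8 as in 1) | O=C1C[C@H]2C(=C)C(=O)C[C@H]2O1 | intermediate
5 | hex-5-enal | C=CCCCC=O | starting material
6 | keto aldehyde (4S; C15 aldehyde; C6 side chain trans to the lactone CH2) | O=C1C[C@H]2[C@H](C[C@@H](C=O)CCC=C)C(=O)C[C@H]2O1 | intermediate
7 | keto alcohol (4S; C15–OH) | O=C1C[C@H]2[C@H](C[C@@H](CO)CCC=C)C(=O)C[C@H]2O1 | intermediate
8 | silyl ether ketone (C15–OTBDPS, C10 ketone) | O=C1C[C@H]2[C@H](C[C@@H](CO[Si](c3ccccc3)(c3ccccc3)C(C)(C)C)CCC=C)C(=O)C[C@H]2O1 | intermediate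
9 | diene (C10=CH2; terminal alkene at C1) | O=C1C[C@H]2[C@H](C[C@@H](CO[Si](c3ccccc3)(c3ccccc3)C(C)(C)C)CCC=C)C(=C)C[C@H]2O1 | intermediate
10 | tricyclic alkene (cyclopentane lactone fused to a cycloheptene, C10=C1) | O=C1C[C@H]2[C@@H]3C[C@@H](CO[Si](c4ccccc4)(c4ccccc4)C(C)(C)C)CCC=C3C[C@H]2O1 | intermediate
11 | C10 triethylsilyl peroxide (both C10 epimers; centre destroyed in step 9) | O=C1C[C@H]2[C@@H]3C[C@@H](CO[Si](c4ccccc4)(c4ccccc4)C(C)(C)C)CCCC3(OO[Si](CC)(CC)CC)C[C@H]2O1 | intermediate
12 | hydroperoxy hydroxy acid (C10–OOH, C8–OH, C12 acid; present as lithium carboxylate) | OC(=O)C[C@H]1[C@@H]2C[C@@H](CO[Si](c3ccccc3)(c3ccccc3)C(C)(C)C)CCCC2(OO)C[C@H]1O | intermediate (not isolated)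
13 | ten-membered keto lactone (C10 ketone; trans 6,12-lactone, 6R; C8–OH; 4S) | C1C(=O)O[C@@H]2C[C@@H](CO[Si](c3ccccc3)(c3ccccc3)C(C)(C)C)CCCC(=O)C[C@@H](O)[C@@H]12 | intermediate
14 | C8 isobutyrate of 13 | C1C(=O)O[C@@H]2C[C@@H](CO[Si](c3ccccc3)(c3ccccc3)C(C)(C)C)CCCC(=O)C[C@@H](OC(=O)C(C)C)[C@@H]12 | intermediate
15 | (E)-enol triflate (C10(OTf)=C1, ring-cis) | C1C(=O)O[C@@H]2C[C@@H](CO[Si](c3ccccc3)(c3ccccc3)C(C)(C)C)CC/C=C(/OS(=O)(=O)C(F)(F)F)C[C@@H](OC(=O)C(C)C)[C@@H]12 | intermediate
16 | (E)-methyl enoate (C10–CO2Me, C1=C10) | C1C(=O)O[C@@H]2C[C@@H](CO[Si](c3ccccc3)(c3ccccc3)C(C)(C)C)CC/C=C(/C(=O)OC)C[C@@H](OC(=O)C(C)C)[C@@H]12 | intermediate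
17 | Mannich base (C11–CH2NMe2; C11 epimers) | CN(C)CC1C(=O)O[C@@H]2C[C@@H](CO[Si](c3ccccc3)(c3ccccc3)C(C)(C)C)CC/C=C(/C(=O)OC)C[C@@H](OC(=O)C(C)C)[C@@H]12 | intermediate (not isolated)
18 | trimethylammonium iodide of 17 | C[N+](C)(C)CC1C(=O)O[C@@H]2C[C@@H](CO[Si](c3ccccc3)(c3ccccc3)C(C)(C)C)CC/C=C(/C(=O)OC)C[C@@H](OC(=O)C(C)C)[C@@H]12.[I-] | intermediate (not isolated)
19 | α-methylene lactone silyl ether (target with C15–OTBDPS) | C=C1C(=O)O[C@@H]2C[C@@H](CO[Si](c3ccccc3)(c3ccccc3)C(C)(C)C)CC/C=C(/C(=O)OC)C[C@@H](OC(=O)C(C)C)[C@@H]12 | intermediate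
20 | CNP0251148.1: (1(10)E,4S,6R,7S,8R)-15-hydroxy-8-isobutyryloxy-14-methoxycarbonyl-germacra-1(10),11(13)-dien-6,12-olide | C=C1C(=O)O[C@@H]2C[C@@H](CO)CC/C=C(/C(=O)OC)C[C@@H](OC(=O)C(C)C)[C@@H]12 | target

**Summary and risks**

Total step count: 14. Longest linear sequence: 14 steps (1 → 20).

Step 9 (Proposed new method). What may go wrong: β-hydride loss from the C6 organocopper (alkene instead of C–O bond formation), approach of the carboxylate to the wrong face of the C6 radical, or hydrogen abstraction by the alkoxy radical before fragmentation. The fallback uses known, stereospecific chemistry; it sets out from 11 and comes back to the route at 13. Mild acid (AcOH, THF/H2O) frees the tricyclic lactone hydroperoxide F1. 4-Nitrobenzoyl chloride in pyridine gives the perester F2, which undergoes Criegee rearrangement (the ring-fusion carbon C6 migrates from C10 to oxygen with retention) to the bridged ketal ester F3. Mild aqueous acid hydrolyses it to the ten-membered hydroxy ketone F4, whose C6 hydroxyl has the configuration opposite to that of the lactone oxygen in the target. MsCl/Et3N gives the mesylate F5. LiOH then opens the 8,12-lactone, and the freed C12 carboxylate displaces the mesylate with inversion (intramolecular SN2), giving 13 after adjustment to pH 6.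

Step 11. What may go wrong: enolisation towards C9, after which the isobutyrate is lost by β-elimination, or unselective formation of regioisomeric enol triflates. The fallback moves the acylation behind the enoate formation so that no leaving group stands β to the enolate; it sets out from 13 and comes back at 16. TESCl/imidazole gives the C8 triethylsilyl ether F6. KN(SiMe3)2/PhNTf2 gives the silyloxy enol triflate F7 (a silyloxy group is not expelled at −78 °C and shields C9 more strongly). Methoxycarbonylation as in step 12 gives the silyloxy enoate F8. Pyridinium p-toluenesulfonate in MeOH removes only the triethylsilyl group to give the hydroxy enoate F9, and acylation as in step 10 gives 16.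

Step 13. What may go wrong: competing γ-deprotonation of the enoate or transannular Michael addition of the lactone enolate to C1. The fallback avoids strong base; it sets out from 16 and comes back at 19. Bredereck's reagent (tBuOCH(NMe2)2, toluene, 90 °C) condenses with the lactone α-CH2 to the aminomethylidene lactone F10. Aqueous HCl/THF gives the hydroxymethylidene lactone F11. Aqueous formaldehyde with K2CO3 then effects deformylative methylenation to 19.

Further compounds
F1 | step 9 | tricyclic lactone hydroperoxide (C10–OOH) | O=C1C[C@H]2[C@@H]3C[C@@H](CO[Si](c4ccccc4)(c4ccccc4)C(C)(C)C)CCCC3(OO)C[C@H]2O1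
F2 | step 9 | 4-nitroperbenzoate of F1 | O=C1C[C@H]2[C@@H]3C[C@@H](CO[Si](c4ccccc4)(c4ccccc4)C(C)(C)C)CCCC3(OOC(=O)c4ccc(cc4)[N+](=O)[O-])C[C@H]2O1
F3 | step 9 | bridged ketal ester (C6–O–C10 ether bridge, C10 4-nitrobenzoate) | O=C1C[C@H]2[C@@H]3C[C@@H](CO[Si](c4ccccc4)(c4ccccc4)C(C)(C)C)CCCC(O3)(OC(=O)c4ccc(cc4)[N+](=O)[O-])C[C@H]2O1
F4 | step 9 | ten-membered hydroxy ketone with intact 8,12-lactone (C6–OH, C10 ketone) | O=C1C[C@H]2[C@@H](O)C[C@@H](CO[Si](c3ccccc3)(c3ccccc3)C(C)(C)C)CCCC(=O)C[C@H]2O1
F5 | step 9 | C6 methanesulfonate of F4 | O=C1C[C@H]2[C@@H](OS(C)(=O)=O)C[C@@H](CO[Si](c3ccccc3)(c3ccccc3)C(C)(C)C)CCCC(=O)C[C@H]2O1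
F6 | step 11 | C8 triethylsilyl ether of 13 | C1C(=O)O[C@@H]2C[C@@H](CO[Si](c3ccccc3)(c3ccccc3)C(C)(C)C)CCCC(=O)C[C@@H](O[Si](CC)(CC)CC)[C@@H]12
F7 | step 11 | (E)-enol triflate with C8–OSiEt3 | C1C(=O)O[C@@H]2C[C@@H](CO[Si](c3ccccc3)(c3ccccc3)C(C)(C)C)CC/C=C(/OS(=O)(=O)C(F)(F)F)C[C@@H](O[Si](CC)(CC)CC)[C@@H]12
F8 | step 11 | (E)-methyl enoate with C8–OSiEt3 | C1C(=O)O[C@@H]2C[C@@H](CO[Si](c3ccccc3)(c3ccccc3)C(C)(C)C)CC/C=C(/C(=O)OC)C[C@@H](O[Si](CC)(CC)CC)[C@@H]12
F9 | step 11 | (E)-methyl enoate with free C8–OH | C1C(=O)O[C@@H]2C[C@@H](CO[Si](c3ccccc3)(c3ccccc3)C(C)(C)C)CC/C=C(/C(=O)OC)C[C@@H](O)[C@@H]12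
F10 | step 13 | α-(dimethylaminomethylidene) lactone | CN(C)C=C1C(=O)O[C@@H]2C[C@@H](CO[Si](c3ccccc3)(c3ccccc3)C(C)(C)C)CC/C=C(/C(=O)OC)C[C@@H](OC(=O)C(C)C)[C@@H]12
F11 | step 13 | α-(hydroxymethylidene) lactone | OC=C1C(=O)O[C@@H]2C[C@@H](CO[Si](c3ccccc3)(c3ccccc3)C(C)(C)C)CC/C=C(/C(=O)OC)C[C@@H](OC(=O)C(C)C)[C@@H]12
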